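**Strategy.** Ring locants: C1(Me)=C2, C3 (benzofuranyl), C4 (aroyl), C5 (resorcinyl), C6. The usual chalcone–diene cycloaddition is set aside. C3 is at once allylic, benzylic to benzofuran C5 (oxygen ortho and para) and β to the ketone. The C3–C4 bond is therefore cut into an allyl cation and the ketone enol. The precursor is acyclic: a linalool-like tertiary styryl carbinol tethered to the aryl ketone, with C5 alone defined and C1 stereorandom. One acid-triggered step erases C1, closes the cyclohexene (linalyl-to-terpinyl topology), places C1=C2, and sets C3 and C4 from C5 as the all-equatorial triad. C4 is thus a linchpin, joined to C5 by an asymmetric Michael addition.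

Key step: step 13

Remarks. TBS = tert-butyldimethylsilyl and prenyl = 3-methylbut-2-en-1-yl. The ring locants above are used for all acyclic precursors as well.
Assumption: the sense of induction in step 6 is taken by analogy with additions of 1,3-dicarbonyl donors to benzylideneacetones under cinchona primary-amine catalysis. If it proves opposite, the pseudo-enantiomeric quinine-derived amine is used.

Step 1
Reactants: 1 2,4-dihydroxyacetophenone
Product: 2 1-[2,4-dihydroxy-3-prenylphenyl]ethan-1-one
Conditions: prenyl bromide (1 equiv), KOH, H2O, 0 °C → rt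
Reagents that add atoms: prenyl bromide (1-bromo-3-methylbut-2-ene), CC(C)=CCBr
Why: C-alkylation of the ambident resorcinolate in water (phenolate C-prenylation) should favour C3, the carbon flanked by both oxygens, and the 5-prenyl and O-prenyl isomers are removed by chromatography.

Step 2
Reactants: 2 1-[2,4-dihydroxy-3-prenylphenyl]ethan-1-one
Product: 3 1-[4-(TBSO)-2-hydroxy-3-prenylphenyl]ethan-1-one
Conditions: TBSCl (1.05 equiv), imidazole, CH2Cl2, 0 °C
Reagents that add atoms: tert-butyldimethylsilyl chloride, CC(C)(C)[Si](C)(C)Cl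
Why: In this silyl ether formation the 2-OH is hydrogen-bonded to the acetyl group and flanked by the prenyl chain, so one equivalent of TBSCl should take only the 4-OH.

Step 3
Reactants: 3 1-[4-(TBSO)-2-hydroxy-3-prenylphenyl]ethan-1-one
Product: 4 3-[4-(TBSO)-2-hydroxy-3-prenylphenyl]-3-oxopropanoic acid
Conditions: LiHMDS (3.3 equiv), THF, −78 °C; CO2; cold dilute HCl
Reagents that add atoms: carbon dioxide, O=C=O
Why: Carboxylation of the phenoxide–enolate polyanion of an o-hydroxyacetophenone at carbon should give the aroylacetic acid, which is kept cold and used at once to avoid decarboxylation.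

Step 4
Reactants: 5 2,4-dihydroxybenzaldehyde
Product: 6 2,4-bis(TBSO)benzaldehyde
Conditions: TBSCl (2.5 equiv), imidazole, DMF, rt
Reagents that add atoms: tert-butyldimethylsilyl chloride, CC(C)(C)[Si](C)(C)Cl
Why: Exhaustive silylation of both unhindered phenols gives ethers that survive bases, organometallics and weak acid and leave with fluoride.

Step 5
Reactants: 6 2,4-bis(TBSO)benzaldehyde
Product: 7 (E)-4-[2,4-bis(TBSO)phenyl]but-3-en-2-one
Conditions: Ph3P=CHCOCH3, toluene, 90 °C
Reagents that add atoms: 1-(triphenyl-λ5-phosphanylidene)propan-2-one, CC(=O)C=P(c1ccccc1)(c1ccccc1)c1ccccc1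
Why: The Wittig reaction of a stabilised ylide is E-selective and base-free, so the aryl silyl ethers are not touched.

Step 6
Reactants: 4 3-[4-(TBSO)-2-hydroxy-3-prenylphenyl]-3-oxopropanoic acid; 7 (E)-4-[2,4-bis(TBSO)phenyl]but-3-en-2-one
Product: 9 (3S)-3-[2,4-bis(TBSO)phenyl]-1-[4-(TBSO)-2-hydroxy-3-prenylphenyl]hexane-1,5-dione, via 2-aroyl-3-aryl-5-oxohexanoic acid (Michael adduct) 8 (not isolated)
Conditions: 9-amino-9-deoxy-epi-quinidine (20 mol %), 4 (1.5 equiv), toluene, rt
Reagents that add atoms: none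
Why: In this iminium-catalysed decarboxylative Michael addition of a β-keto acid to a benzylideneacetone, the primary amine activates 7, the quinuclidine binds the acid so that one enone face is attacked and ring C5 is set (S), and loss of CO2 from 8 makes the C4–C5 bond formation irreversible.

Step 7
Reactants: 9 (3S)-1,5-diketone
Product: 10 (3S)-3-[2,4-bis(TBSO)phenyl]-5-hydroxy-1-[4-(TBSO)-2-hydroxy-3-prenylphenyl]-5-methylhept-6-en-1-one (both epimers at the carbinol carbon, ring C1; may rest partly as the cyclic hemiketal)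
Conditions: LaCl3·2LiCl (1.1 equiv), vinylMgBr (2.3 equiv), THF, −78 °C; aq NH4Cl
Reagents that add atoms: vinylmagnesium bromide, C=C[Mg]Br
Why: In this lanthanide-assisted Grignard 1,2-addition the first equivalent turns the aryl ketone into its chelated ortho-phenoxide, a vinylogous carboxylate that is inert at −78 °C, so only the methyl ketone reacts, and the uncontrolled C1 carbinol centre is of no consequence because step 13 erases it.

Step 8
Reactants: 11 4-bromobenzene-1,3-diol (4-bromoresorcinol)
Product: 12 4-bromo-6-iodobenzene-1,3-diol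
Conditions: NIS (1 equiv), MeCN, 0 °C
Reagents that add atoms: N-iodosuccinimide, O=C1CCC(=O)N1I
Why: Electrophilic aromatic iodination under non-basic conditions should go to C6 (ortho to one OH and para to the other) rather than to the crowded C2.

Step 9
Reactants: 12 4-bromo-6-iodobenzene-1,3-diol; 13 1-ethynyl-3,5-dimethoxybenzene
Product: 15 5-bromo-2-(3,5-dimethoxyphenyl)-1-benzofuran-6-ol, via 4-bromo-6-[(3,5-dimethoxyphenyl)ethynyl]benzene-1,3-diol 14 (not isolated)
Conditions: PdCl2(PPh3)2 (3 mol %), CuI (5 mol %), Et3N, DMF, rt then 60 °C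
Reagents that add atoms: none
Why: Sonogashira coupling takes C–I in preference to C–Br, and the only hydroxyl ortho to the alkyne closes the furan by 5-endo-dig hydroalkoxylation, which leaves Br at benzofuran C5 and OH at C6.

Step 10
Reactants: 15 5-bromo-2-(3,5-dimethoxyphenyl)-1-benzofuran-6-ol
Product: 16 5-(5-bromo-6-hydroxy-1-benzofuran-2-yl)benzene-1,3-diol
Conditions: BBr3 (3 equiv), CH2Cl2, −78 °C → rt; H2O
Reagents that add atoms: none
Why: Lewis-acid cleavage of aryl methyl ethers is standard on 2-arylbenzofurans and is done here while no acid-sensitive group is present.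

Step 11
Reactants: 16 5-(5-bromo-6-hydroxy-1-benzofuran-2-yl)benzene-1,3-diol
Product: 17 5-bromo-6-(TBSO)-2-[3,5-bis(TBSO)phenyl]-1-benzofuran
Conditions: TBSCl (4 equiv), imidazole, DMF, rt
Reagents that add atoms: tert-butyldimethylsilyl chloride, CC(C)(C)[Si](C)(C)Cl
Why: Exhaustive silylation caps all three phenols, in particular the C6 oxygen that would otherwise close a 2H-chromene on the cation of step 13.

Step 12
Reactants: 10 tertiary vinyl carbinol; 17 5-bromo-6-(TBSO)-2-[3,5-bis(TBSO)phenyl]-1-benzofuran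
Product: 18 (3S,6E)-7-{6-(TBSO)-2-[3,5-bis(TBSO)phenyl]-1-benzofuran-5-yl}-3-[2,4-bis(TBSO)phenyl]-5-hydroxy-1-[4-(TBSO)-2-hydroxy-3-prenylphenyl]-5-methylhept-6-en-1-one (both C1 epimers)
Conditions: Pd2(dba)3 (2.5 mol %), P(t-Bu)3·HBF4 (10 mol %), Cy2NMe (2 equiv), dioxane, 70 °C
Reagents that add atoms: none
Why: In this Mizoroki–Heck reaction the aryl group adds to the unsubstituted vinyl terminus and syn β-hydride elimination, impossible toward the fully substituted carbinol carbon, gives the E-styryl carbinol, while the trisubstituted prenyl alkene does not insert.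

Step 13
Reactants: 18 (3S,6E)-styryl carbinol (both C1 epimers)
Product: 20 [4-(TBSO)-2-hydroxy-3-prenylphenyl]{(1R,2R,6S)-6-[2,4-bis(TBSO)phenyl]-2-{6-(TBSO)-2-[3,5-bis(TBSO)phenyl]-1-benzofuran-5-yl}-4-methylcyclohex-3-en-1-yl}methanone (ring locants 3R,4R,5S, all-trans), via (4S)-2-methyl-2-[(E)-2-(benzofuran-5-yl)ethenyl]-4,6-diaryl-3,4-dihydro-2H-pyran 19 (not isolated)
Conditions: (PhO)2P(O)OH (10 mol %), (CF3)2CHOH–CH2Cl2 1:4, 4 Å MS, 0.01 M, −20 °C → rt
Reagents that add atoms: none
Why: Proposed new method: the acid ionises the tertiary allylic C1–OH of both C1 epimers of 18 to one planar C1–C2–C3 allyl cation delocalised into benzofuran C5 with its ortho (C6–OTBS) and para (O1) oxygens, so that C1 is erased; capture by the ketone oxygen at C1 with proton loss (dihydropyran 19) and E1 loss of a proton (dienes) are both reversible under the conditions, whereas attack on C3 by the enol carbon C4, released next to the cation each time 19 re-ionises, gives a ketone that cannot re-ionise and so drains the whole manifold into 20. The closest known reaction types are the thermal Claisen rearrangement of 2-vinyl-3,4-dihydro-2H-pyrans to 4-acylcyclohexenes, the ionisation–recombination O-to-C shift of allyl vinyl ethers in ionising media, the acid-catalysed SN1 allylation of enolisable carbonyl compounds with allylic alcohols, and the linalyl-to-terpinyl cation cyclisation, which has the same ring topology. The cyclohexene closes 6-endo with respect to the allyl cation and enol-exo with respect to the nucleophile, the only other C–C closure (C4 to C1) being a strained four-membered ring. C3 and C4 are both controlled by the resident C5 centre through a staggered, half-chair-like transition state: the C5 aryl group sits equatorial (anti to the forming bond), allylic 1,3-strain places H5 in the enol plane so that the aroyl carbon ends equatorial, and the E-configured cation terminus keeps the benzofuranyl group pseudo-equatorial, which together give the 3,5-cis-diaryl, 4-trans-aroyl (3R,4R,5S) array. The step needs C- over O-alkylation (secured by the reversibility of every C–O bond to C1), C3 over C1 attack (ring size) and silence of the other π-nucleophiles: every phenol oxygen within reach of the cation is silylated, the only C5-aryl carbon within reach is meta to both of its oxygens, and the weak acid should not protonate the prenyl or the product alkene. An axial-aroyl C4 epimer, if formed, has the same C3/C5 relation and can equilibrate through the enol to the all-equatorial ketone.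

Step 14
Reactants: 20 hexakis-TBS ether of the target
Product: 21 [2,4-dihydroxy-3-prenylphenyl]{(1R,2R,6S)-6-(2,4-dihydroxyphenyl)-2-[2-(3,5-dihydroxyphenyl)-6-hydroxy-1-benzofuran-5-yl]-4-methylcyclohex-3-en-1-yl}methanone (CNP0150120.1)
Conditions: TBAF (7 equiv), AcOH (7 equiv), THF, 0 °C
Reagents that add atoms: none
Why: Fluoride cleavage of the six aryl silyl ethers under acetic acid buffering stays close to neutral, so C4 should not epimerise and neither prenyl–phenol cyclisation nor ketalisation should set in.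

**Compound list**
1 | 2,4-dihydroxyacetophenone | CC(=O)c1ccc(O)cc1O | starting material
2 | 1-[2,4-dihydroxy-3-prenylphenyl]ethan-1-one | CC(=O)c1ccc(O)c(CC=C(C)C)c1O | intermediate
3 | 1-[4-(TBSO)-2-hydroxy-3-prenylphenyl]ethan-1-one | CC(=O)c1ccc(O[Si](C)(C)C(C)(C)C)c(CC=C(C)C)c1O | intermediate
4 | 3-[4-(TBSO)-2-hydroxy-3-prenylphenyl]-3-oxopropanoic acid | OC(=O)CC(=O)c1ccc(O[Si](C)(C)C(C)(C)C)c(CC=C(C)C)c1O | intermediate
5 | 2,4-dihydroxybenzaldehyde | O=Cc1ccc(O)cc1O | starting material
6 | 2,4-bis(TBSO)benzaldehyde | O=Cc1ccc(O[Si](C)(C)C(C)(C)C)cc1O[Si](C)(C)C(C)(C)C | intermediate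
7 | (E)-4-[2,4-bis(TBSO)phenyl]but-3-en-2-one | CC(=O)/C=C/c1ccc(O[Si](C)(C)C(C)(C)C)cc1O[Si](C)(C)C(C)(C)C | intermediate
8 | Michael adduct β-keto acid (C5 defined, C4 epimers) | CC(C)=CCc1c(O[Si](C)(C)C(C)(C)C)ccc(C(=O)C(C(=O)O)[C@@H](c2ccc(O[Si](C)(C)C(C)(C)C)cc2O[Si](C)(C)C(C)(C)C)CC(C)=O)c1O | intermediate (not isolated)
9 | (3S)-1,5-diketone | CC(C)=CCc1c(O[Si](C)(C)C(C)(C)C)ccc(C(=O)C[C@@H](c2ccc(O[Si](C)(C)C(C)(C)C)cc2O[Si](C)(C)C(C)(C)C)CC(C)=O)c1O | intermediate
10 | (3S)-tertiary vinyl carbinol (C1 epimers) | CC(C)=CCc1c(O[Si](C)(C)C(C)(C)C)ccc(C(=O)C[C@@H](c2ccc(O[Si](C)(C)C(C)(C)C)cc2O[Si](C)(C)C(C)(C)C)CC(C)(O)C=C)c1O | intermediate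
11 | 4-bromobenzene-1,3-diol | Oc1ccc(Br)c(O)c1 | starting material
12 | 4-bromo-6-iodobenzene-1,3-diol | Oc1cc(O)c(I)cc1Br | intermediate
13 | 1-ethynyl-3,5-dimethoxybenzene | C#Cc1cc(OC)cc(OC)c1 | starting material
14 | 4-bromo-6-[(3,5-dimethoxyphenyl)ethynyl]benzene-1,3-diol | Oc1cc(O)c(C#Cc2cc(OC)cc(OC)c2)cc1Br | intermediate (not isolated)
15 | 5-bromo-2-(3,5-dimethoxyphenyl)-1-benzofuran-6-ol | COc1cc(OC)cc(-c2cc3cc(Br)c(O)cc3o2)c1 | intermediate
16 | 5-(5-bromo-6-hydroxy-1-benzofuran-2-yl)benzene-1,3-diol | Oc1cc(O)cc(-c2cc3cc(Br)c(O)cc3o2)c1 | intermediate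
17 | 5-bromo-6-(TBSO)-2-[3,5-bis(TBSO)phenyl]-1-benzofuran | CC(C)(C)[Si](C)(C)Oc1cc(O[Si](C)(C)C(C)(C)C)cc(-c2cc3cc(Br)c(O[Si](C)(C)C(C)(C)C)cc3o2)c1 | intermediate
18 | (3S,6E)-styryl carbinol (C1 epimers) | CC(C)=CCc1c(O[Si](C)(C)C(C)(C)C)ccc(C(=O)C[C@@H](c2ccc(O[Si](C)(C)C(C)(C)C)cc2O[Si](C)(C)C(C)(C)C)CC(C)(O)/C=C/c2cc3cc(-c4cc(O[Si](C)(C)C(C)(C)C)cc(O[Si](C)(C)C(C)(C)C)c4)oc3cc2O[Si](C)(C)C(C)(C)C)c1O | intermediate
19 | (4S)-2-methyl-2-styryl-4,6-diaryl-3,4-dihydro-2H-pyran (C2 epimers) | CC(C)=CCc1c(O[Si](C)(C)C(C)(C)C)ccc(C2=C[C@@H](c3ccc(O[Si](C)(C)C(C)(C)C)cc3O[Si](C)(C)C(C)(C)C)CC(C)(/C=C/c3cc4cc(-c5cc(O[Si](C)(C)C(C)(C)C)cc(O[Si](C)(C)C(C)(C)C)c5)oc4cc3O[Si](C)(C)C(C)(C)C)O2)c1O | intermediate (not isolated)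
20 | hexakis-TBS ether of the target, all-trans | CC(C)=CCc1c(O[Si](C)(C)C(C)(C)C)ccc(C(=O)[C@@H]2[C@@H](c3ccc(O[Si](C)(C)C(C)(C)C)cc3O[Si](C)(C)C(C)(C)C)CC(C)=C[C@H]2c2cc3cc(-c4cc(O[Si](C)(C)C(C)(C)C)cc(O[Si](C)(C)C(C)(C)C)c4)oc3cc2O[Si](C)(C)C(C)(C)C)c1O | intermediate
21 | CNP0150120.1 | CC(C)=CCc1c(O)ccc(C(=O)[C@@H]2[C@@H](c3ccc(O)cc3O)CC(C)=C[C@H]2c2cc3cc(-c4cc(O)cc(O)c4)oc3cc2O)c1O | target

**Step count.** Total steps: 14. Longest linear sequence: 8 (steps 1, 2, 3, 6, 7, 12, 13, 14).

**Steps most likely to fail**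

1. Step 13 (Proposed new method).
- What may go wrong: enol formation may be too slow. The cation is then lost through elimination and oligomerisation, or through desilylative capture by a neighbouring aryl silyl ether. Closure through a transition state with the C5 aryl group axial could also erode facial selectivity.
- Fallback, which uses known chemistry: Lewis-acid-mediated SN1 alkylation of a preformed silyl enol ether (Mukaiyama type) at low temperature. It sets out from 18. TMSOTf/Et3N (CH2Cl2, −78 → 0 °C) gives the (Z)-trimethylsilyl enol ether that also carries the C1–OTMS group and the aryl 2-OTMS ether F1.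
- Return: ZnBr2 or catalytic TMSOTf at −78 °C ionises the allylic silyl ether, and the enol silane closes C3–C4. A mild aqueous work-up frees the 2-OH, and the route is rejoined at 20.

2. Step 6.
- What may go wrong: protodecarboxylation of the β-keto acid may outrun the addition. Face discrimination may also be poor with the hindered, electron-rich enone.
- Fallback: donor and acceptor are exchanged, so that C5–C6 is formed instead of C4–C5. It sets out from 4 and 6. A decarboxylative Knoevenagel–Doebner condensation (catalytic piperidine/AcOH, toluene, 50 °C) gives the 2′-hydroxychalcone F2.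
- Return: a cinchona-thiourea-catalysed Michael addition of allyl acetoacetate gives the allyl 2-acetyl-5-oxopentanoate adduct F3. Pd(PPh3)4/morpholine (deallylation and decarboxylation) then returns to 9.

3. Step 7.
- What may go wrong: the basic vinyl Grignard reagent may enolise the methyl ketone. That would return starting material or start a retro-Michael cleavage that erodes C5.
- Fallback: a far less basic acetylide is added and the aryl–vinyl bond is made by a different coupling. It sets out from 9. Ethynylmagnesium bromide (THF, 0 °C) gives the tertiary propargylic alcohol F4.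
- Return: Pd-catalysed hydrostannation (Bu3SnH, PdCl2(PPh3)2) gives the (E)-β-tributylstannyl allylic alcohol F5. Stille coupling with 17 (Pd(PPh3)4, CuI, DMF, 70 °C) rejoins the route at 18, bypassing 10 and step 12.

**Further compounds**
F1 | step 13 | (Z)-TMS enol ether of 18 with C1–OTMS and aryl 2-OTMS | CC(C)=CCc1c(O[Si](C)(C)C(C)(C)C)ccc(/C(O[Si](C)(C)C)=C/[C@@H](c2ccc(O[Si](C)(C)C(C)(C)C)cc2O[Si](C)(C)C(C)(C)C)CC(C)(O[Si](C)(C)C)/C=C/c2cc3cc(-c4cc(O[Si](C)(C)C(C)(C)C)cc(O[Si](C)(C)C(C)(C)C)c4)oc3cc2O[Si](C)(C)C(C)(C)C)c1O[Si](C)(C)C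
F2 | step 6 | (E)-3-[2,4-bis(TBSO)phenyl]-1-[4-(TBSO)-2-hydroxy-3-prenylphenyl]prop-2-en-1-one | CC(C)=CCc1c(O[Si](C)(C)C(C)(C)C)ccc(C(=O)/C=C/c2ccc(O[Si](C)(C)C(C)(C)C)cc2O[Si](C)(C)C(C)(C)C)c1O
F3 | step 6 | allyl 2-acetyl-3-[2,4-bis(TBSO)phenyl]-5-[4-(TBSO)-2-hydroxy-3-prenylphenyl]-5-oxopentanoate (C5 as in 9, C6 epimers) | CC(C)=CCc1c(O[Si](C)(C)C(C)(C)C)ccc(C(=O)C[C@@H](c2ccc(O[Si](C)(C)C(C)(C)C)cc2O[Si](C)(C)C(C)(C)C)C(C(C)=O)C(=O)OCC=C)c1O
F4 | step 7 | (3S)-3-[2,4-bis(TBSO)phenyl]-5-hydroxy-1-[4-(TBSO)-2-hydroxy-3-prenylphenyl]-5-methylhept-6-yn-1-one (C1 epimers) | CC(C)=CCc1c(O[Si](C)(C)C(C)(C)C)ccc(C(=O)C[C@@H](c2ccc(O[Si](C)(C)C(C)(C)C)cc2O[Si](C)(C)C(C)(C)C)CC(C)(O)C#C)c1O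
F5 | step 7 | (3S,6E)-7-(tributylstannyl) analogue of 10 (C1 epimers) | CC(C)=CCc1c(O[Si](C)(C)C(C)(C)C)ccc(C(=O)C[C@@H](c2ccc(O[Si](C)(C)C(C)(C)C)cc2O[Si](C)(C)C(C)(C)C)CC(C)(O)/C=C/[Sn](CCCC)(CCCC)CCCC)c1O
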